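Ring B (C5–C6–C7–C8–C9–C10, eudesmane numbering) is closed last, through the C7–C8 bond. The key step exploits the 2-substituted acrylate on C7: the unit C7–C11(=C13H2)CO2Me is the signature of a radical addition–β-fragmentation (SH2′) on a 2-(sulfonylmethyl)enoate. Its precursor is a monocyclic ring A cyclohexene that carries a vinyl group on quaternary C10 and, trans to it on C5, a sulfonyl enoate arm. In one operation, hydroboration turns the vinyl group into a C8 radical source, 6-exo cyclisation closes ring B, sets C7 and unveils the acrylate. C10 comes from an asymmetric Diels–Alder reaction, C5 from a Claisen rearrangement, and the (Z)-coumarate from a late Z-selective olefination.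

Key step: step 8

Atom numbers are those of the eudesmane skeleton of the target: ring A = C1, C2, C3, C4, C5, C10; ring B = C5, C6, C7, C8, C9, C10; C14 = methyl on C10; C15 = oxygenated carbon on C4; C11, C12, C13 = acrylate carbons on C7. β is the face of the C10 methyl group.

Remark: the (R,R)-TADDOL is taken as the enantiomer that leads to (1S)-configured 3; should the sense of induction be the opposite one, the (S,S)-diol is used and nothing else changes.

Step 1
Reactants: 1 (E)-3-[(tert-butyldimethylsilyl)oxy]-N,N-dimethylbuta-1,3-dien-1-amine; 2 methacrolein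
Product: 3 (1S,2R)-4-[(tert-butyldimethylsilyl)oxy]-2-(dimethylamino)-1-methylcyclohex-3-ene-1-carbaldehyde (endo adduct, CHO cis to NMe2; used crude)
Conditions: (R,R)-1-naphthyl-TADDOL (20 mol %), toluene, −80 °C
Reagents that add atoms: none
Why: Hydrogen-bond-catalysed asymmetric Diels–Alder reaction that builds ring A, in which the amino-bearing diene terminus bonds to the α-carbon of the enal and the chiral diol, bound to the aldehyde, shields one face so that the quaternary carbon (later C10) is set by catalyst control, while the endo-derived amino centre is removed in step 2.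

Step 2
Reactants: 3 (1S,2R)-4-[(tert-butyldimethylsilyl)oxy]-2-(dimethylamino)-1-methylcyclohex-3-ene-1-carbaldehyde
Product: 5 (R)-4-methyl-4-vinylcyclohex-2-en-1-one, via vinyl silyl enol ether 4 (not isolated)
Conditions: Ph3PCH3Br, KOtBu, THF, 0 °C to rt; then 1 M HCl, THF, 0 °C
Reagents that add atoms: methyltriphenylphosphonium bromide, C[P+](c1ccccc1)(c1ccccc1)c1ccccc1.[Br-]
Why: Wittig methylenation of the non-enolisable neopentyl aldehyde gives C9=C8, and acid hydrolysis of the silyl enol ether with β-elimination of dimethylamine should then give the 4,4-disubstituted enone without touching the quaternary centre.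

Step 3
Reactants: 5 (R)-4-methyl-4-vinylcyclohex-2-en-1-one
Product: 6 (R)-2-iodo-4-methyl-4-vinylcyclohex-2-en-1-one
Conditions: I2, pyridine, CH2Cl2, 0 °C to rt
Reagents that add atoms: iodine, II
Why: α-Iodination of the enone by conjugate addition of pyridine, iodination of the enolate and E1cB loss of pyridine places on C4 the handle that later becomes C15; no stereocentre is touched.

Step 4
Reactants: 6 (R)-2-iodo-4-methyl-4-vinylcyclohex-2-en-1-one
Product: 7 (1S,4R)-2-iodo-4-methyl-4-vinylcyclohex-2-en-1-ol (OH cis to the methyl group)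
Conditions: (R)-2-methyl-CBS-oxazaborolidine (15 mol %), catecholborane, toluene, −78 °C
Reagents that add atoms: none
Why: CBS reduction in which the iodoalkene arm acts as the large group, so that the (R)-catalyst should give the 1S carbinol (C3–OH on the β face) under catalyst control; catecholborane at −78 °C leaves the vinyl group alone, and the diastereomer that stems from the minor enantiomer of 6 is removable by chromatography.

Step 5
Reactants: 7 (1S,4R)-2-iodo-4-methyl-4-vinylcyclohex-2-en-1-ol
Product: 9 2-[(1R,6R)-2-iodo-6-methyl-6-vinylcyclohex-2-en-1-yl]acetaldehyde, via allyl vinyl ether 8 (not isolated)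
Conditions: Hg(OAc)2 (0.3 equiv), ethyl vinyl ether, reflux; evaporation; xylenes, Et3N (trace), sealed tube, 170 °C
Reagents that add atoms: ethyl vinyl ether, C=COCC
Why: Transvinylation followed by Claisen rearrangement, a suprafacial [3,3] shift that transfers the C3–O configuration to the new C5–C6 bond on the β face (H5 α, C6 trans to the C10 vinyl group), moves the alkene to C3=C4 and delivers C7 as an aldehyde.

Step 6
Reactants: 9 2-[(1R,6R)-2-iodo-6-methyl-6-vinylcyclohex-2-en-1-yl]acetaldehyde; 10 trimethyl 2-phosphonoacrylate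
Product: 11 methyl (2Z)-4-[(1R,6R)-2-iodo-6-methyl-6-vinylcyclohex-2-en-1-yl]-2-[(phenylsulfanyl)methyl]but-2-enoate (ester trans to the ring arm expected as the main isomer)
Conditions: PhSH, NaH, THF, 0 °C; then 10; then 9, 0 °C to rt
Reagents that add atoms: thiophenol, Sc1ccccc1
Why: Tandem thia-Michael addition/Horner–Wadsworth–Emmons olefination, in which thiolate addition to the phosphonoacrylate generates the phosphonate anion that olefinates the aldehyde; both alkene isomers lead to the same product in step 8.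

Step 7
Reactants: 11 methyl (2Z)-4-[(1R,6R)-2-iodo-6-methyl-6-vinylcyclohex-2-en-1-yl]-2-[(phenylsulfanyl)methyl]but-2-enoate
Product: 12 methyl (2Z)-4-[(1R,6R)-2-iodo-6-methyl-6-vinylcyclohex-2-en-1-yl]-2-[(phenylsulfonyl)methyl]but-2-enoate
Conditions: (NH4)6Mo7O24·4H2O (10 mol %), 30% H2O2, EtOH, 0 °C to rt
Reagents that add atoms: hydrogen peroxide, OO
Why: Molybdate-catalysed peroxide oxidation of sulfide to sulfone is selective for sulfur over the isolated and electron-poor alkenes and gives the leaving group that can carry a radical chain.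

Step 8
Reactants: 12 methyl (2Z)-4-[(1R,6R)-2-iodo-6-methyl-6-vinylcyclohex-2-en-1-yl]-2-[(phenylsulfonyl)methyl]but-2-enoate
Product: 14 methyl 2-[(2R,4aS,8aR)-8-iodo-4a-methyl-1,2,3,4,4a,5,6,8a-octahydronaphthalen-2-yl]prop-2-enoate, via B-alkylcatecholborane 13 (not isolated)
Conditions: catecholborane, MeC(O)NMe2 (cat.), CH2Cl2, 40 °C; then t-BuOH; then t-BuON=NOt-Bu (cat.), benzene (0.01 M), 45 °C
Reagents that add atoms: none
Why: Anti-Markovnikov hydroboration of the monosubstituted vinyl group puts boron on C8; tert-butoxyl radical then releases the primary C8 radical from the B-alkylcatecholborane, this radical adds to C7 of the enoate, and the C11 radical expels PhSO2•, which attacks the next borane and carries the chain, so that the C7–C8 bond and the C11=C13 methylene arise together. The closest known reaction type is the tin-free radical allylation of B-alkylcatecholboranes by 2-(sulfonylmethyl)acrylates, run here within one molecule as a radical SH2′ cyclisation. Ring B closes in the 6-exo-trig mode. C7 is set by a chair-like transition state that is held by the trans-diequatorial C10–C9 and C5–C6 bonds on ring A and keeps the forming C7–C11 bond equatorial, which should give the 7β side chain cis to the C10 methyl group, while C5 and C10 are carried over unchanged. The step needs hydroboration of the vinyl group only, which its monosubstitution secures against the trisubstituted iodoalkene and the electron-poor enoate, and ring closure faster than 1,5-hydrogen transfer from C6 or 5-exo attack on C4, which the polarity match between the nucleophilic alkyl radical and the enoate is expected to secure.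

Step 9
Reactants: 14 methyl 2-[(2R,4aS,8aR)-8-iodo-4a-methyl-1,2,3,4,4a,5,6,8a-octahydronaphthalen-2-yl]prop-2-enoate
Product: 15 methyl 2-[(2R,4aR,8aR)-8-(hydroxymethyl)-4a-methyl-1,2,3,4,4a,5,6,8a-octahydronaphthalen-2-yl]prop-2-enoate
Conditions: Bu3SnCH2OH, Pd(PPh3)4 (5 mol %), BHT (trace), 1,4-dioxane, 90 °C
Reagents that add atoms: (tributylstannyl)methanol, CCCC[Sn](CCCC)(CCCC)CO
Why: Stille cross-coupling in which zerovalent palladium inserts into the C4–I bond and the hydroxymethyl group is transferred from tin, which installs C15 with the C3=C4 alkene and all stereocentres retained.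

Step 10
Reactants: 15 methyl 2-[(2R,4aR,8aR)-8-(hydroxymethyl)-4a-methyl-1,2,3,4,4a,5,6,8a-octahydronaphthalen-2-yl]prop-2-enoate; 16 (diphenoxyphosphoryl)acetic acid
Product: 17 methyl 2-[(2R,4aR,8aR)-8-({[(diphenoxyphosphoryl)acetyl]oxy}methyl)-4a-methyl-1,2,3,4,4a,5,6,8a-octahydronaphthalen-2-yl]prop-2-enoate
Conditions: EDC·HCl, DMAP (cat.), CH2Cl2, 0 °C to rt
Reagents that add atoms: none
Why: Carbodiimide (Steglich) esterification of the unhindered primary allylic alcohol; no stereocentre is involved.

Step 11
Reactants: 17 methyl 2-[(2R,4aR,8aR)-8-({[(diphenoxyphosphoryl)acetyl]oxy}methyl)-4a-methyl-1,2,3,4,4a,5,6,8a-octahydronaphthalen-2-yl]prop-2-enoate; 18 4-[(tert-butyldimethylsilyl)oxy]benzaldehyde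
Product: 20 methyl 2-[(2R,4aR,8aR)-8-({[(2Z)-3-(4-hydroxyphenyl)prop-2-enoyl]oxy}methyl)-4a-methyl-1,2,3,4,4a,5,6,8a-octahydronaphthalen-2-yl]prop-2-enoate (CNP0161949.2), via silyl-protected ester 19 (not isolated)
Conditions: NaH, THF, −78 to −20 °C; then HF·pyridine, 0 °C
Reagents that add atoms: none
Why: Z-selective Horner–Wadsworth–Emmons olefination with a diaryl phosphonoacetate, whose fast and irreversible elimination from the syn adduct should give the cis enoate, followed in the same flask by fluoride cleavage of the aryl silyl ether.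

Compound list
1 | (E)-3-[(tert-butyldimethylsilyl)oxy]-N,N-dimethylbuta-1,3-dien-1-amine | CN(C)/C=C/C(=C)O[Si](C)(C)C(C)(C)C | starting material
2 | methacrolein (2-methylprop-2-enal) | CC(=C)C=O | starting material
3 | (1S,2R)-4-[(tert-butyldimethylsilyl)oxy]-2-(dimethylamino)-1-methylcyclohex-3-ene-1-carbaldehyde | O=C[C@@]1(C)CCC(O[Si](C)(C)C(C)(C)C)=C[C@H]1N(C)C | intermediate
4 | (1R,6R)-3-[(tert-butyldimethylsilyl)oxy]-N,N,6-trimethyl-6-vinylcyclohex-2-en-1-amine | C=C[C@@]1(C)CCC(O[Si](C)(C)C(C)(C)C)=C[C@H]1N(C)C | intermediate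
5 | (R)-4-methyl-4-vinylcyclohex-2-en-1-one | O=C1C=C[C@@](C)(C=C)CC1 | intermediate
6 | (R)-2-iodo-4-methyl-4-vinylcyclohex-2-en-1-one | O=C1C(I)=C[C@@](C)(C=C)CC1 | intermediate
7 | (1S,4R)-2-iodo-4-methyl-4-vinylcyclohex-2-en-1-ol (OH cis to methyl) | O[C@@H]1C(I)=C[C@@](C)(C=C)CC1 | intermediate
8 | (1S,4R)-2-iodo-4-methyl-4-vinylcyclohex-2-en-1-yl vinyl ether | C=CO[C@@H]1C(I)=C[C@@](C)(C=C)CC1 | intermediate
9 | 2-[(1R,6R)-2-iodo-6-methyl-6-vinylcyclohex-2-en-1-yl]acetaldehyde | O=CC[C@H]1C(I)=CCC[C@]1(C)C=C | intermediate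
10 | trimethyl 2-phosphonoacrylate [methyl 2-(dimethoxyphosphoryl)prop-2-enoate] | C=C(C(=O)OC)P(=O)(OC)OC | starting material
11 | methyl (2Z)-4-[(1R,6R)-2-iodo-6-methyl-6-vinylcyclohex-2-en-1-yl]-2-[(phenylsulfanyl)methyl]but-2-enoate | COC(=O)/C(CSc1ccccc1)=C/C[C@H]1C(I)=CCC[C@]1(C)C=C | intermediate
12 | methyl (2Z)-4-[(1R,6R)-2-iodo-6-methyl-6-vinylcyclohex-2-en-1-yl]-2-[(phenylsulfonyl)methyl]but-2-enoate | COC(=O)/C(CS(=O)(=O)c1ccccc1)=C/C[C@H]1C(I)=CCC[C@]1(C)C=C | intermediate
13 | B-alkylcatecholborane from 12 (the C10 vinyl group has become CH2CH2–B(O2C6H4); other centres as in 12) | COC(=O)/C(CS(=O)(=O)c1ccccc1)=C/C[C@H]1C(I)=CCC[C@]1(C)CCB1Oc2ccccc2O1 | intermediate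
14 | methyl 2-[(2R,4aS,8aR)-8-iodo-4a-methyl-1,2,3,4,4a,5,6,8a-octahydronaphthalen-2-yl]prop-2-enoate (5α-H, 7β side chain, 10β-methyl) | C=C(C(=O)OC)[C@@H]1CC[C@@]2(C)CCC=C(I)[C@@H]2C1 | intermediate
15 | methyl 2-[(2R,4aR,8aR)-8-(hydroxymethyl)-4a-methyl-1,2,3,4,4a,5,6,8a-octahydronaphthalen-2-yl]prop-2-enoate | C=C(C(=O)OC)[C@@H]1CC[C@@]2(C)CCC=C(CO)[C@@H]2C1 | intermediate
16 | (diphenoxyphosphoryl)acetic acid | OC(=O)CP(=O)(Oc1ccccc1)Oc1ccccc1 | starting material
17 | methyl 2-[(2R,4aR,8aR)-8-({[(diphenoxyphosphoryl)acetyl]oxy}methyl)-4a-methyl-1,2,3,4,4a,5,6,8a-octahydronaphthalen-2-yl]prop-2-enoate | C=C(C(=O)OC)[C@@H]1CC[C@@]2(C)CCC=C(COC(=O)CP(=O)(Oc3ccccc3)Oc3ccccc3)[C@@H]2C1 | intermediate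
18 | 4-[(tert-butyldimethylsilyl)oxy]benzaldehyde | O=Cc1ccc(O[Si](C)(C)C(C)(C)C)cc1 | starting material
19 | methyl 2-[(2R,4aR,8aR)-8-({[(2Z)-3-{4-[(tert-butyldimethylsilyl)oxy]phenyl}prop-2-enoyl]oxy}methyl)-4a-methyl-1,2,3,4,4a,5,6,8a-octahydronaphthalen-2-yl]prop-2-enoate | C=C(C(=O)OC)[C@@H]1CC[C@@]2(C)CCC=C(COC(=O)/C=C\c3ccc(O[Si](C)(C)C(C)(C)C)cc3)[C@@H]2C1 | intermediate
20 | methyl 2-[(2R,4aR,8aR)-8-({[(2Z)-3-(4-hydroxyphenyl)prop-2-enoyl]oxy}methyl)-4a-methyl-1,2,3,4,4a,5,6,8a-octahydronaphthalen-2-yl]prop-2-enoate | C=C(C(=O)OC)[C@@H]1CC[C@@]2(C)CCC=C(COC(=O)/C=C\c3ccc(O)cc3)[C@@H]2C1 | target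

Total step count: 11. Longest linear sequence: 11 steps (1 and 2 to 20).

Steps most likely to fail

Step 8 (key step). The borane may also reduce the enoate during the hydroboration, the sulfonyl radical may fail to carry the chain at the dilution needed, or the C8 radical may be lost by 1,5-hydrogen transfer from C6 before it closes the ring. The fallback separates radical generation from hydroboration and sets out from sulfone 12. Hydroboration with 9-BBN (THF, 0 °C to rt) and oxidation with NaBO3·4H2O give the primary alcohol methyl (2Z)-4-[(1R,6R)-6-(2-hydroxyethyl)-2-iodo-6-methylcyclohex-2-en-1-yl]-2-[(phenylsulfonyl)methyl]but-2-enoate F1. PPh3, I2 and imidazole (CH2Cl2, 0 °C) convert it into the primary iodide methyl (2Z)-4-[(1R,6R)-2-iodo-6-(2-iodoethyl)-6-methylcyclohex-2-en-1-yl]-2-[(phenylsulfonyl)methyl]but-2-enoate F2. Et3B and air in benzene at rt then start an iodine-atom-transfer chain: ethyl radical abstracts only the sp3-bound iodine, the C8 radical cyclises and expels PhSO2•, and Et3B returns ethyl radical from the sulfonyl radical. The route is rejoined at 14.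

Step 5. Vinyl transfer to the hindered, iodine-flanked secondary alcohol may stay incomplete, and the allyl vinyl ether may eliminate to a diene or lose iodine at the temperature that a rearrangement next to the quaternary carbon needs. The fallback sets out from alcohol 7 and uses a Johnson–Claisen rearrangement (MeC(OEt)3, EtCO2H cat., 140 °C). The ketene acetal formed in the flask rearranges at lower temperature with the same suprafacial transfer and gives ethyl 2-[(1R,6R)-2-iodo-6-methyl-6-vinylcyclohex-2-en-1-yl]acetate F3. Reduction with iBu2AlH (CH2Cl2, −78 °C) stops at the aldehyde and rejoins the route at 9.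

Step 11. Erosion of the cis geometry during the olefination, or conjugate addition of the phosphonate anion to the acrylate, may compete. The fallback makes the cis acid apart from the skeleton and sets out from alcohol 15, so that step 10 is not needed. Aldehyde 18 and ethyl (diphenoxyphosphoryl)acetate (NaH, THF, −78 °C) give ethyl (2Z)-3-{4-[(tert-butyldimethylsilyl)oxy]phenyl}prop-2-enoate F4, a simple compound on which geometric isomers can be separated. LiOH (THF/H2O, rt) cleaves ester and silyl ether to (2Z)-3-(4-hydroxyphenyl)prop-2-enoic acid F5. Mitsunobu esterification (PPh3, DIAD, THF, 0 °C), in which the carboxylic acid reacts in preference to the phenol, joins F5 to 15 and comes back to the route at 20.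

Further compounds
F1 | step 8 | methyl (2Z)-4-[(1R,6R)-6-(2-hydroxyethyl)-2-iodo-6-methylcyclohex-2-en-1-yl]-2-[(phenylsulfonyl)methyl]but-2-enoate | COC(=O)/C(CS(=O)(=O)c1ccccc1)=C/C[C@H]1C(I)=CCC[C@]1(C)CCO
F2 | step 8 | methyl (2Z)-4-[(1R,6R)-2-iodo-6-(2-iodoethyl)-6-methylcyclohex-2-en-1-yl]-2-[(phenylsulfonyl)methyl]but-2-enoate | COC(=O)/C(CS(=O)(=O)c1ccccc1)=C/C[C@H]1C(I)=CCC[C@]1(C)CCI
F3 | step 5 | ethyl 2-[(1R,6R)-2-iodo-6-methyl-6-vinylcyclohex-2-en-1-yl]acetate | CCOC(=O)C[C@H]1C(I)=CCC[C@]1(C)C=C
F4 | step 11 | ethyl (2Z)-3-{4-[(tert-butyldimethylsilyl)oxy]phenyl}prop-2-enoate | CCOC(=O)/C=C\c1ccc(O[Si](C)(C)C(C)(C)C)cc1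
F5 | step 11 | (2Z)-3-(4-hydroxyphenyl)prop-2-enoic acid | OC(=O)/C=C\c1ccc(O)cc1
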